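## Analysis of the target

- The target 31 is a trimeric acylphloroglucinol with three six-membered carbocycles. Ring A is a fully substituted aromatic phloroglucinol: C1 carries the butanoyl group, C2, C4 and C6 carry hydroxyls, and C3 and C5 each carry a methylene bridge.
- Ring B is an enolised 2-acetyl-4,4-dimethylcyclohexane-1,3,5-trione and ring C is its 2-propanoyl homologue. Each is joined through its one remaining ring carbon to one of the bridges.
- There is no stereocentre: both quaternary carbons carry two methyl groups, so the problem is purely constitutional.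
- The sensitive parts are the acidic, chelating, C/O-ambident triketone enols, the three phenols on an electron-rich ring, and the two methylene bridges. Under base the bridges can open by retro-Michael reaction to quinone methides and close again, which scrambles the outer rings.
- The difficulty is the near-symmetry. Ring A has a local mirror plane through C1 and C4, and rings B and C differ by a single CH2 in the acyl chain. Any symmetrical double alkylation of a butanoylphloroglucinol would therefore give a statistical mixture of homologues that are very hard to separate.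
- The strategy rests on the two arm-bearing carbons C3 and C5 of ring A, which flank the C4 hydroxyl. Ring A is assembled so that C3 arrives as a protected hydroxymethyl carbon and C5 as a methyl carbon, with the three oxygens masked differently and C1 still C–H. The two arms can then be used one after the other.

## Retrosynthetic reasoning

**Bridge to ring B.** The last bond cut is the one between the C3 methylene of ring A and ring B, which gives dimer 26 and acetyl triketone 28. This is the natural polarity: an ortho-quinone methide of ring A as acceptor and the free ring carbon of the triketone as donor. Cutting it last keeps ring B away from every earlier reagent. The forward step has to unmask the ring A phenoxides and expel the benzylic acetate without opening the first bridge.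

**Bridge to ring C.** The bond between the C5 methylene and ring C is cut next, which gives bromide 22 and propanoyl triketone 24. In 22 the only free phenol is ortho to the bromomethyl arm and para to the acetoxymethyl arm. Bromide leaves far faster than acetate, so the forward step must form a quinone methide at one arm only.

**Adjusting the arms.** Compound 22 goes back to 21 (phenol from the ethyl ether next to the butanoyl carbonyl) and then to 20 (bromide from the methyl arm). The methyl group is oxidised at a stage where the ring has no hydrogen left and the other arm is an ester, so that its benzylic hydrogens are deactivated. The ether cleavage is placed after the ketone is in, because only then is it chelation-assisted and mild.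

**Butanoyl group.** Acetate 20 comes from silyl ether 18, and the aryl–acyl bond of 18 is cut to aryl bromide 15 and butanoyl chloride 16. A Lewis-acid acylation is ruled out by the acid-labile benzylic silyl ether on an electron-rich ring, so the acyl group enters through an aryllithium. Bromide 15 comes from bromophenol 14, and 14 from phenol 13 by substitution at its single ring hydrogen.

**Ring A.** Phenol 13 is cut at two ring bonds, C1–C2 and C3–C4, to cyclobutenone 4 and siloxyalkyne 8. This one step delivers all six substituents of ring A: two arms at different oxidation levels, three oxygens as OH, OSi and OEt, and one ring hydrogen at the future butanoyl position. The forward reaction must control only the orientation of the alkyne.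

**Annulation partners.** Cyclobutenone 4 is cut across the four-membered ring to the ketene from propanoyl chloride 1 and ethoxyethyne 2. Siloxyalkyne 8 is cut at the O–C(sp) bond to terminal alkyne 5.

**Outer rings.** Triketones 24 and 28 are cut at the two C–CH3 bonds of the quaternary carbon, back to the commercial acylphloroglucinols 23 and 27. This is done on the monomers, where by-products of the methylation are cheap to remove.

## Alternatives that were turned down

**Alternative 1:**
- Disconnection: one C–CH3 bond at the quaternary carbon of ring B and one at that of ring C, leading to the all-aromatic trimer A2 with ring A as its tribenzyl ether.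
- Forward key step: twofold base-mediated C-methylation of A2 at the two methyl-bearing ring carbons, which dearomatises both outer rings and gives tribenzyl ether A1. Hydrogenolysis would finish the synthesis.
- For: it is the shortest route on paper, every intermediate before the last stage is a robust arene, and the methylation is the same reaction type used here in steps 10 and 12.
- Against: each outer ring of A2 can also be alkylated on oxygen or at the bridge-bearing carbon, and the losses multiply over two rings. The strongly basic medium acts on a compound that already has both bridges, so retro-Michael scrambling is invited. Above all, A2 has the same near-symmetric ring A with two different outer rings, so the arm differentiation is simply moved into the synthesis of A2.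
- Comparison: Alternative 1 is stronger on step count. The chosen route offers a built-in answer to the differentiation problem and does the mixture-prone methylation on the simple monomers 23 and 27.

**Alternative 2:**
- Disconnection: within ring B, the bond from the ring carbonyl carbon to the bridge-bearing carbon and the bond from the silyloxy carbon to the future acetyl-bearing carbon.
- Forward key step: thermal annulation of cyclobutenone A3 with siloxyalkyne A4, which already carries the protected ring A benzyl group. The quaternary carbon from A3 prevents aromatisation, so the cascade stops at dienone A5.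
- For: the gem-dimethyl triketone ring is made directly, with no C- versus O-methylation issue. A3 is a better-precedented annulation partner than the monomethyl cyclobutenone 4, and the bridge is formed together with the ring.
- Against: one annulation makes one outer ring, so ring C needs a second alkyne arm and a second annulation. Ring A in A5 still has two equivalent free positions, so the differentiation problem returns. The acetyl group must still be put on the dienone, and A4 is a multistep fragment.
- Comparison: the same pericyclic cascade is used, but on a ring that is available in one step from 27. Alternative 2 is stronger on precedent for the cyclobutenone and on avoiding the methylation. The chosen route spends the annulation on ring A, where it removes the actual difficulty, and is shorter.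

**Alternative 3:**
- Disconnection: in each outer ring, the bond between the acyl-bearing ring carbon and the carbonyl carbon next to the quaternary carbon, with each acyl-enol unit masked as an isoxazole. This leads to the bis-isoxazole diester A6.
- Forward key step: reductive cleavage of both N–O bonds of A6, then alkoxide-induced double Claisen cyclisation of the freed enaminones onto their methyl esters, closing rings B and C as bis-enaminone A7. Hydrolysis of the enaminones and debenzylation would follow.
- For: the sensitive triketones stay masked until the end, the position of each acyl group is fixed by construction, and the acetyl and propanoyl arms are different building blocks.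
- Against: A6 is long and heavily functionalised, with two stereocentres that add nothing but diastereomer mixtures. Attaching two different arms to ring A is again a sequential differentiation problem. Each Claisen closure attacks an ester next to a quaternary carbon, two rings must close in one operation, and the final enaminone hydrolysis needs conditions under which the bridges can scramble.
- Comparison: Alternative 3 is stronger on regiocontrol of the acyl groups and does not depend on quinone methide chemistry. The chosen route is much shorter and convergent, because rings B and C are made in one step each.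

Key step: step 3

Remark: each triketone ring is written as the single enol tautomer of the target SMILES; the tautomers interconvert freely and are one compound in practice.

## Route

Step 1
Reactants: 1 propanoyl chloride; 2 ethoxyethyne
Product: 4 3-ethoxy-4-methylcyclobut-2-en-1-one (racemic), via methylketene 3 (not isolated)
Conditions: Et3N, Et2O, 0 °C → rt, slow addition of 1 to excess 2
Reagents that add atoms: none
Why: Dehydrochlorination gives the ketene, which adds [2+2] to the ynol ether; the nucleophilic terminal alkyne carbon bonds to the ketene carbonyl carbon, so the ethoxy group ends at C3 and the methyl at C4.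

Step 2
Reactants: 5 tert-butyldimethyl(prop-2-yn-1-yloxy)silane
Product: 8 tert-butyldimethyl{[3-(triisopropylsilyloxy)prop-2-yn-1-yl]oxy}silane, via lithium acetylide 6 (not isolated), via lithium ynolate 7 (not isolated)
Conditions: n-BuLi, THF, −78 °C; LiOOt-Bu (from t-BuOOH and LiN(SiMe3)2), −78 → 0 °C; TIPSOTf, −78 °C → rt
Reagents that add atoms: tert-butyl hydroperoxide CC(C)(C)OO; triisopropylsilyl trifluoromethanesulfonate CC(C)[Si](OS(=O)(=O)C(F)(F)F)(C(C)C)C(C)C
Why: Electrophilic oxygen transfer from the lithium peroxide to the acetylide gives the ynolate, which the bulky silyl triflate traps on oxygen (acetylide oxidation followed by O-silylation); the low temperature keeps the ynolate from losing silanolate.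

Step 3
Reactants: 4 3-ethoxy-4-methylcyclobut-2-en-1-one; 8 tert-butyldimethyl{[3-(triisopropylsilyloxy)prop-2-yn-1-yl]oxy}silane
Product: 13 2-[(tert-butyldimethylsilyloxy)methyl]-5-ethoxy-6-methyl-3-(triisopropylsilyloxy)phenol, via vinylketene 9 (not isolated), via vinylcyclobutenone 10 (not isolated), via dienylketene 11 (not isolated), via cyclohexadienone 12 (not isolated)
Conditions: 8 (1.3 equiv), toluene, 80 °C then 110 °C, sealed vessel
Reagents that add atoms: none
Why: Heating opens 4 by conrotatory 4π electrocyclic cleavage of its C1–C4 bond to vinylketene 9. The ketene C=C of 9 adds to siloxyalkyne 8 in a regioselective [2+2] cycloaddition in which the nucleophilic alkyne carbon (the one bearing the siloxymethyl group) bonds to the ketene carbonyl carbon, giving 10. A second 4π opening gives dienylketene 11, whose 6π electrocyclisation joins the ketene carbon to the methyl-bearing terminus and closes the six-membered ring as dienone 12; tautomerisation then aromatises it to 13. The closest known reaction type is the Danheiser benzannulation of cyclobutenones with siloxyalkynes to resorcinol monosilyl ethers. The one new ring is thus closed by 6π electrocyclisation, after the cycloaddition and ring opening have made the C1–C2 and C3–C4 bonds of the phenol. No stereocentre survives, since the sp3 carbons of 4, 10 and 12 are racemic and become planar on aromatisation. The step needs only regioselectivity in the [2+2] event, and the strong polarisation of the ynol silyl ether secures it. This places the siloxymethyl carbon next to the free hydroxyl and the silyloxy carbon next to the ring C–H.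

Step 4
Reactants: 13 2-[(tert-butyldimethylsilyloxy)methyl]-5-ethoxy-6-methyl-3-(triisopropylsilyloxy)phenol
Product: 14 4-bromo-2-[(tert-butyldimethylsilyloxy)methyl]-5-ethoxy-6-methyl-3-(triisopropylsilyloxy)phenol
Conditions: NBS (1.0 equiv), CH2Cl2, −78 → 0 °C, dark
Reagents that add atoms: N-bromosuccinimide O=C1CCC(=O)N1Br
Why: Electrophilic aromatic bromination at the only ring hydrogen, which is para to the free hydroxyl and flanked by two oxygen-bearing carbons; the neutral conditions spare the benzylic silyl ether.

Step 5
Reactants: 14 4-bromo-2-[(tert-butyldimethylsilyloxy)methyl]-5-ethoxy-6-methyl-3-(triisopropylsilyloxy)phenol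
Product: 15 tert-butyl{[3-bromo-4-ethoxy-5-methyl-2,6-bis(triisopropylsilyloxy)phenyl]methoxy}dimethylsilane
Conditions: TIPSOTf, 2,6-lutidine, CH2Cl2, 0 °C → rt
Reagents that add atoms: triisopropylsilyl trifluoromethanesulfonate CC(C)[Si](OS(=O)(=O)C(F)(F)F)(C(C)C)C(C)C
Why: O-silylation of the hindered phenol with the silyl triflate removes the acidic proton before the organolithium step and gives an aryl silyl ether that survives acid, radicals and a boron trihalide.

Step 6
Reactants: 15 tert-butyl{[3-bromo-4-ethoxy-5-methyl-2,6-bis(triisopropylsilyloxy)phenyl]methoxy}dimethylsilane; 16 butanoyl chloride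
Product: 18 1-{3-[(tert-butyldimethylsilyloxy)methyl]-6-ethoxy-5-methyl-2,4-bis(triisopropylsilyloxy)phenyl}butan-1-one, via aryllithium 17 (not isolated)
Conditions: t-BuLi (2.1 equiv), Et2O, −78 °C; then transfer into 16 (3 equiv), Et2O, −78 °C
Reagents that add atoms: none
Why: Bromine–lithium exchange followed by acylation of the aryllithium by inverse addition to the acid chloride; the doubly ortho-substituted ketone resists a second addition, and the low temperature in ether holds back retro-Brook migration of the neighbouring silyl group.

Step 7
Reactants: 18 1-{3-[(tert-butyldimethylsilyloxy)methyl]-6-ethoxy-5-methyl-2,4-bis(triisopropylsilyloxy)phenyl}butan-1-one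
Product: 20 [3-butanoyl-4-ethoxy-5-methyl-2,6-bis(triisopropylsilyloxy)phenyl]methyl acetate, via benzylic alcohol 19 (not isolated)
Conditions: HF·pyridine, pyridine, THF, 0 °C → rt; then Ac2O (excess), DMAP (cat.), rt
Reagents that add atoms: acetic anhydride CC(=O)OC(C)=O
Why: Acidic fluoride cleaves the primary alkyl silyl ether much faster than the two aryl triisopropylsilyl ethers, and acetylation in the same flask turns the labile benzylic alcohol into an ester whose benzylic hydrogens are deactivated towards bromine atoms.

Step 8
Reactants: 20 [3-butanoyl-4-ethoxy-5-methyl-2,6-bis(triisopropylsilyloxy)phenyl]methyl acetate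
Product: 21 [3-(bromomethyl)-5-butanoyl-4-ethoxy-2,6-bis(triisopropylsilyloxy)phenyl]methyl acetate
Conditions: NBS (1.05 equiv), AIBN (cat.), NaHCO3 (solid), PhCF3, 80 °C
Reagents that add atoms: N-bromosuccinimide O=C1CCC(=O)N1Br
Why: Wohl–Ziegler bromination; the ring has no hydrogen left, and the electrophilic bromine atom prefers the methyl group over the acetoxymethyl hydrogens and the ketone α-hydrogens, both of which are polarity-mismatched, while the solid base suppresses acid-catalysed α-bromination.

Step 9
Reactants: 21 [3-(bromomethyl)-5-butanoyl-4-ethoxy-2,6-bis(triisopropylsilyloxy)phenyl]methyl acetate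
Product: 22 [3-(bromomethyl)-5-butanoyl-4-hydroxy-2,6-bis(triisopropylsilyloxy)phenyl]methyl acetate
Conditions: BBr3 (1.1 equiv), CH2Cl2, −78 → −40 °C; cold water quench, no base; used crude
Reagents that add atoms: none
Why: Chelation-assisted dealkylation of an aryl alkyl ether ortho to a ketone: boron binds the carbonyl and ether oxygens and bromide attacks the ethyl group; one equivalent at low temperature leaves the less basic silyl ethers and the acetate alone, and a bromide reagent cannot scramble the benzylic halide.

Step 10
Reactants: 23 1-(2,4,6-trihydroxyphenyl)propan-1-one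
Product: 24 3,5-dihydroxy-4,4-dimethyl-2-propanoylcyclohexa-2,5-dien-1-one
Conditions: MeI (2.2 equiv), NaOMe, MeOH, 0 °C → rt
Reagents that add atoms: iodomethane CI
Why: Dearomatising double C-methylation of the phloroglucinolate, the second methyl entering at the carbon already methylated; O-methyl and ring-dimethyl isomers are expected by-products and should be removable through the higher acidity of the triketone.

Step 11
Reactants: 22 [3-(bromomethyl)-5-butanoyl-4-hydroxy-2,6-bis(triisopropylsilyloxy)phenyl]methyl acetate; 24 3,5-dihydroxy-4,4-dimethyl-2-propanoylcyclohexa-2,5-dien-1-one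
Product: 26 {3-butanoyl-5-[(2,4-dihydroxy-3,3-dimethyl-6-oxo-5-propanoylcyclohexa-1,4-dien-1-yl)methyl]-4-hydroxy-2,6-bis(triisopropylsilyloxy)phenyl}methyl acetate, via ortho-quinone methide 25 (not isolated)
Conditions: 24 (1.1 equiv), i-Pr2NEt (2.5 equiv), THF, −78 → −30 °C; then dilute HCl
Reagents that add atoms: none
Why: The single phenoxide expels the ortho bromide to give the ortho-quinone methide, and the triketone enolate adds through its free ring carbon (Michael addition); at this temperature the para acetate, a much poorer leaving group on an acyl-substituted ring, should stay.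

Step 12
Reactants: 27 1-(2,4,6-trihydroxyphenyl)ethan-1-one
Product: 28 2-acetyl-3,5-dihydroxy-4,4-dimethylcyclohexa-2,5-dien-1-one
Conditions: MeI (2.2 equiv), NaOMe, MeOH, 0 °C → rt
Reagents that add atoms: iodomethane CI
Why: The same dearomatising double C-methylation as in step 10, applied to the acetyl homologue.

Step 13
Reactants: 26 {3-butanoyl-5-[(2,4-dihydroxy-3,3-dimethyl-6-oxo-5-propanoylcyclohexa-1,4-dien-1-yl)methyl]-4-hydroxy-2,6-bis(triisopropylsilyloxy)phenyl}methyl acetate; 28 2-acetyl-3,5-dihydroxy-4,4-dimethylcyclohexa-2,5-dien-1-one
Product: 31 2-acetyl-6-({3-butanoyl-5-[(2,4-dihydroxy-3,3-dimethyl-6-oxo-5-propanoylcyclohexa-1,4-dien-1-yl)methyl]-2,4,6-trihydroxyphenyl}methyl)-3,5-dihydroxy-4,4-dimethylcyclohexa-2,5-dien-1-one (CNP0315613.0), via triphenol acetate 29 (not isolated), via quinone methide 30 (not isolated)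
Conditions: 28 (1.2 equiv), TBAF (excess), THF, −40 → 0 °C, short reaction time; then 1 M HCl
Reagents that add atoms: none
Why: Fluoride removes both aryl silyl groups, the phenoxide expels the benzylic acetate to give the ring A quinone methide, and the enolate of 28 adds through its free ring carbon (fluoride-triggered quinone methide formation and Michael addition); prompt acidification returns the neutral triketones before the bridges can exchange.

## Compound list

1 | propanoyl chloride | CCC(Cl)=O | starting material
2 | ethoxyethyne | CCOC#C | starting material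
3 | methylketene (prop-1-en-1-one; not isolated) | CC=C=O | intermediate
4 | 3-ethoxy-4-methylcyclobut-2-en-1-one (racemic) | CCOC1=CC(=O)C1C | intermediate
5 | tert-butyldimethyl(prop-2-yn-1-yloxy)silane | C#CCO[Si](C)(C)C(C)(C)C | starting material
6 | lithium 3-(tert-butyldimethylsilyloxy)prop-1-yn-1-ide (not isolated) | [Li]C#CCO[Si](C)(C)C(C)(C)C | intermediate
7 | lithium 3-(tert-butyldimethylsilyloxy)prop-1-yn-1-olate (not isolated) | [Li]OC#CCO[Si](C)(C)C(C)(C)C | intermediate
8 | tert-butyldimethyl{[3-(triisopropylsilyloxy)prop-2-yn-1-yl]oxy}silane | CC(C)[Si](OC#CCO[Si](C)(C)C(C)(C)C)(C(C)C)C(C)C | intermediate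
9 | (Z)-3-ethoxypenta-1,3-dien-1-one (expected geometry; not isolated) | C/C=C(\OCC)C=C=O | intermediate
10 | 2-[(tert-butyldimethylsilyloxy)methyl]-4-(1-ethoxyprop-1-en-1-yl)-3-(triisopropylsilyloxy)cyclobut-2-en-1-one (racemic; not isolated) | O=C1C(CO[Si](C)(C)C(C)(C)C)=C(O[Si](C(C)C)(C(C)C)C(C)C)C1/C(OCC)=C/C | intermediate
11 | 2-[(tert-butyldimethylsilyloxy)methyl]-5-ethoxy-3-(triisopropylsilyloxy)hepta-1,3,5-trien-1-one (geometry as needed for closure; not isolated) | O=C=C(CO[Si](C)(C)C(C)(C)C)/C(O[Si](C(C)C)(C(C)C)C(C)C)=C\C(OCC)=C\C | intermediate
12 | 2-[(tert-butyldimethylsilyloxy)methyl]-5-ethoxy-6-methyl-3-(triisopropylsilyloxy)cyclohexa-2,4-dien-1-one (racemic; not isolated) | O=C1C(CO[Si](C)(C)C(C)(C)C)=C(O[Si](C(C)C)(C(C)C)C(C)C)C=C(OCC)C1C | intermediate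
13 | 2-[(tert-butyldimethylsilyloxy)methyl]-5-ethoxy-6-methyl-3-(triisopropylsilyloxy)phenol | Cc1c(O)c(CO[Si](C)(C)C(C)(C)C)c(O[Si](C(C)C)(C(C)C)C(C)C)cc1OCC | intermediate
14 | 4-bromo-2-[(tert-butyldimethylsilyloxy)methyl]-5-ethoxy-6-methyl-3-(triisopropylsilyloxy)phenol | Cc1c(O)c(CO[Si](C)(C)C(C)(C)C)c(O[Si](C(C)C)(C(C)C)C(C)C)c(Br)c1OCC | intermediate
15 | tert-butyl{[3-bromo-4-ethoxy-5-methyl-2,6-bis(triisopropylsilyloxy)phenyl]methoxy}dimethylsilane | Cc1c(O[Si](C(C)C)(C(C)C)C(C)C)c(CO[Si](C)(C)C(C)(C)C)c(O[Si](C(C)C)(C(C)C)C(C)C)c(Br)c1OCC | intermediate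
16 | butanoyl chloride | CCCC(Cl)=O | starting material
17 | {3-[(tert-butyldimethylsilyloxy)methyl]-6-ethoxy-5-methyl-2,4-bis(triisopropylsilyloxy)phenyl}lithium (not isolated) | Cc1c(O[Si](C(C)C)(C(C)C)C(C)C)c(CO[Si](C)(C)C(C)(C)C)c(O[Si](C(C)C)(C(C)C)C(C)C)c([Li])c1OCC | intermediate
18 | 1-{3-[(tert-butyldimethylsilyloxy)methyl]-6-ethoxy-5-methyl-2,4-bis(triisopropylsilyloxy)phenyl}butan-1-one | CCCC(=O)c1c(O[Si](C(C)C)(C(C)C)C(C)C)c(CO[Si](C)(C)C(C)(C)C)c(O[Si](C(C)C)(C(C)C)C(C)C)c(C)c1OCC | intermediate
19 | 1-[6-ethoxy-3-(hydroxymethyl)-5-methyl-2,4-bis(triisopropylsilyloxy)phenyl]butan-1-one (not isolated) | CCCC(=O)c1c(O[Si](C(C)C)(C(C)C)C(C)C)c(CO)c(O[Si](C(C)C)(C(C)C)C(C)C)c(C)c1OCC | intermediate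
20 | [3-butanoyl-4-ethoxy-5-methyl-2,6-bis(triisopropylsilyloxy)phenyl]methyl acetate | CCCC(=O)c1c(O[Si](C(C)C)(C(C)C)C(C)C)c(COC(C)=O)c(O[Si](C(C)C)(C(C)C)C(C)C)c(C)c1OCC | intermediate
21 | [3-(bromomethyl)-5-butanoyl-4-ethoxy-2,6-bis(triisopropylsilyloxy)phenyl]methyl acetate | CCCC(=O)c1c(O[Si](C(C)C)(C(C)C)C(C)C)c(COC(C)=O)c(O[Si](C(C)C)(C(C)C)C(C)C)c(CBr)c1OCC | intermediate
22 | [3-(bromomethyl)-5-butanoyl-4-hydroxy-2,6-bis(triisopropylsilyloxy)phenyl]methyl acetate | CCCC(=O)c1c(O[Si](C(C)C)(C(C)C)C(C)C)c(COC(C)=O)c(O[Si](C(C)C)(C(C)C)C(C)C)c(CBr)c1O | intermediate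
23 | 1-(2,4,6-trihydroxyphenyl)propan-1-one | CCC(=O)c1c(O)cc(O)cc1O | starting material
24 | 3,5-dihydroxy-4,4-dimethyl-2-propanoylcyclohexa-2,5-dien-1-one | CCC(=O)C1=C(O)C(C)(C)C(O)=CC1=O | intermediate
25 | [5-butanoyl-3-methylidene-4-oxo-2,6-bis(triisopropylsilyloxy)cyclohexa-1,5-dien-1-yl]methyl acetate (not isolated) | CCCC(=O)C1=C(O[Si](C(C)C)(C(C)C)C(C)C)C(COC(C)=O)=C(O[Si](C(C)C)(C(C)C)C(C)C)C(=C)C1=O | intermediate
26 | {3-butanoyl-5-[(2,4-dihydroxy-3,3-dimethyl-6-oxo-5-propanoylcyclohexa-1,4-dien-1-yl)methyl]-4-hydroxy-2,6-bis(triisopropylsilyloxy)phenyl}methyl acetate | CCCC(=O)c1c(O[Si](C(C)C)(C(C)C)C(C)C)c(COC(C)=O)c(O[Si](C(C)C)(C(C)C)C(C)C)c(CC2=C(O)C(C)(C)C(O)=C(C(=O)CC)C2=O)c1O | intermediate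
27 | 1-(2,4,6-trihydroxyphenyl)ethan-1-one | CC(=O)c1c(O)cc(O)cc1O | starting material
28 | 2-acetyl-3,5-dihydroxy-4,4-dimethylcyclohexa-2,5-dien-1-one | CC(=O)C1=C(O)C(C)(C)C(O)=CC1=O | intermediate
29 | {3-butanoyl-5-[(2,4-dihydroxy-3,3-dimethyl-6-oxo-5-propanoylcyclohexa-1,4-dien-1-yl)methyl]-2,4,6-trihydroxyphenyl}methyl acetate (not isolated) | CCCC(=O)c1c(O)c(COC(C)=O)c(O)c(CC2=C(O)C(C)(C)C(O)=C(C(=O)CC)C2=O)c1O | intermediate
30 | 4-butanoyl-2-[(2,4-dihydroxy-3,3-dimethyl-6-oxo-5-propanoylcyclohexa-1,4-dien-1-yl)methyl]-3,5-dihydroxy-6-methylidenecyclohexa-2,4-dien-1-one (not isolated) | CCCC(=O)C1=C(O)C(=C)C(=O)C(CC2=C(O)C(C)(C)C(O)=C(C(=O)CC)C2=O)=C1O | intermediate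
31 | 2-acetyl-6-({3-butanoyl-5-[(2,4-dihydroxy-3,3-dimethyl-6-oxo-5-propanoylcyclohexa-1,4-dien-1-yl)methyl]-2,4,6-trihydroxyphenyl}methyl)-3,5-dihydroxy-4,4-dimethylcyclohexa-2,5-dien-1-one (CNP0315613.0) | CCCC(=O)c1c(O)c(CC2=C(O)C(C)(C)C(O)=C(C(C)=O)C2=O)c(O)c(CC2=C(O)C(C)(C)C(O)=C(C(=O)CC)C2=O)c1O | target

## Step count and least certain steps

Total step count: 13. Longest linear sequence: 10 steps (steps 1, 3, 4, 5, 6, 7, 8, 9, 11 and 13).

**Step 3 (key step).** The ethoxy-substituted vinylketene may dimerise or acylate the product phenol faster than it combines with the equally electron-rich siloxyalkyne, and the ring opening of a 3-alkoxycyclobutenone may need temperatures at which the alkyne decomposes. The fallback sets out from siloxyalkyne 8 and comes back at phenol 13. It makes the same vinylketene by base-induced 1,4-elimination at room temperature instead of by ring opening. Commercial ethyl 3-oxopentanoate F1 is converted with triethyl orthoformate and catalytic acid into ethyl (E)-3-ethoxypent-2-enoate F2, saponified to (E)-3-ethoxypent-2-enoic acid F3, and converted with oxalyl chloride into (E)-3-ethoxypent-2-enoyl chloride F4. Et3N removes HCl from F4 in the presence of 8, which gives vinylketene 9 (or its double-bond isomer, which converges on the same product) and then cycloadduct 10. This is collected and only then heated in toluene to give 13.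

**Step 6.** Migration of the neighbouring triisopropylsilyl group from oxygen to the lithiated carbon (retro-Brook rearrangement), or proton transfer from the α-position of the acid chloride to the hindered aryllithium, would consume the organometallic. The fallback sets out from 15 and comes back at 18. After the same exchange at −78 °C the aryllithium is trapped at once with butanal, the fastest available electrophile, to give 1-{3-[(tert-butyldimethylsilyloxy)methyl]-6-ethoxy-5-methyl-2,4-bis(triisopropylsilyloxy)phenyl}butan-1-ol F5. Oxidation of F5 with Dess–Martin periodinane gives 18.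

**Step 8.** Bromination may run on to the dibromide before the methyl compound is consumed, or hydrogen abstraction may be shared with the other benzylic position, so that no clean monobromide results. The fallback sets out from 20 and comes back at 26. It carries the arm one oxidation level higher, where no leaving-group chemistry is needed.
- Excess NBS drives 20 to [3-butanoyl-5-(dibromomethyl)-4-ethoxy-2,6-bis(triisopropylsilyloxy)phenyl]methyl acetate F6.
- AgNO3 in aqueous acetone hydrolyses F6 to [3-butanoyl-4-ethoxy-5-formyl-2,6-bis(triisopropylsilyloxy)phenyl]methyl acetate F7.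
- BCl3 cleaves the doubly chelated ethyl ether to give [3-butanoyl-5-formyl-4-hydroxy-2,6-bis(triisopropylsilyloxy)phenyl]methyl acetate F8.
- Knoevenagel condensation of F8 with 24 under L-proline catalysis, with Hantzsch ester reducing the alkylidene triketone in the same flask, gives 26 with carbon-only attachment.

**Step 9.** The ethyl ether cleaves more slowly than a methyl ether, and on warming the benzylic acetate may be exchanged for bromide or a silyl ether lost. The product is also a reactive ortho-hydroxybenzyl bromide that may ionise during work-up. The fallback sets out from 20 and comes back at 26. It reorders the events so that no benzylic bromide is present during the ether cleavage.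
- BCl3 cleaves the ethyl ether of 20 to the stable phenol [3-butanoyl-4-hydroxy-5-methyl-2,6-bis(triisopropylsilyloxy)phenyl]methyl acetate F9.
- TBSOTf and 2,6-lutidine give {3-butanoyl-4-[(tert-butyldimethylsilyl)oxy]-5-methyl-2,6-bis(triisopropylsilyloxy)phenyl}methyl acetate F10.
- NBS and AIBN give {3-(bromomethyl)-5-butanoyl-4-[(tert-butyldimethylsilyl)oxy]-2,6-bis(triisopropylsilyloxy)phenyl}methyl acetate F11.
- One equivalent of TBAF at −78 °C in the presence of 24 removes the most labile silyl group, the one ortho to the ketone. This releases quinone methide 25 and gives 26.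

**Step 11.** The quinone methide may dimerise if the enolate adds slowly, or the phenoxide may also expel the para acetate, which would lead to alkylation at both arms by the same triketone. The fallback sets out from 22 and comes back at 26 and makes no new compound. The bromide is ionised under non-basic conditions with AgOTf and 2,6-di-tert-butylpyridine in CH2Cl2 at −40 °C in the presence of 24. The phenol stays protonated, the benzylic cation is captured by the neutral enol on carbon, and the acetate arm cannot leave.

**Step 13.** Under the basic fluoride conditions the methylene bridges may open by retro-Michael reaction and exchange the acetyl and propanoyl rings, or an adjacent phenol may close onto a triketone carbonyl with loss of water. The fallback sets out from 26 and comes back at 31 and makes no new compound. The silyl groups are removed with HF·pyridine, and triphenol acetate 29 is isolated. The last bridge is then formed under acid catalysis, with Sc(OTf)3 (cat.) in nitromethane in the presence of 28, by way of the benzylic cation. No phenoxide is formed, so no bridge can fragment.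

## Further compounds

F1 | step 3 | ethyl 3-oxopentanoate | CCC(=O)CC(=O)OCC
F2 | step 3 | ethyl (E)-3-ethoxypent-2-enoate | CC/C(OCC)=C\C(=O)OCC
F3 | step 3 | (E)-3-ethoxypent-2-enoic acid | CC/C(OCC)=C\C(=O)O
F4 | step 3 | (E)-3-ethoxypent-2-enoyl chloride | CC/C(OCC)=C\C(=O)Cl
F5 | step 6 | 1-{3-[(tert-butyldimethylsilyloxy)methyl]-6-ethoxy-5-methyl-2,4-bis(triisopropylsilyloxy)phenyl}butan-1-ol (racemic) | CCCC(O)c1c(O[Si](C(C)C)(C(C)C)C(C)C)c(CO[Si](C)(C)C(C)(C)C)c(O[Si](C(C)C)(C(C)C)C(C)C)c(C)c1OCC
F6 | step 8 | [3-butanoyl-5-(dibromomethyl)-4-ethoxy-2,6-bis(triisopropylsilyloxy)phenyl]methyl acetate | CCCC(=O)c1c(O[Si](C(C)C)(C(C)C)C(C)C)c(COC(C)=O)c(O[Si](C(C)C)(C(C)C)C(C)C)c(C(Br)Br)c1OCC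
F7 | step 8 | [3-butanoyl-4-ethoxy-5-formyl-2,6-bis(triisopropylsilyloxy)phenyl]methyl acetate | CCCC(=O)c1c(O[Si](C(C)C)(C(C)C)C(C)C)c(COC(C)=O)c(O[Si](C(C)C)(C(C)C)C(C)C)c(C=O)c1OCC
F8 | step 8 | [3-butanoyl-5-formyl-4-hydroxy-2,6-bis(triisopropylsilyloxy)phenyl]methyl acetate | CCCC(=O)c1c(O[Si](C(C)C)(C(C)C)C(C)C)c(COC(C)=O)c(O[Si](C(C)C)(C(C)C)C(C)C)c(C=O)c1O
F9 | step 9 | [3-butanoyl-4-hydroxy-5-methyl-2,6-bis(triisopropylsilyloxy)phenyl]methyl acetate | CCCC(=O)c1c(O[Si](C(C)C)(C(C)C)C(C)C)c(COC(C)=O)c(O[Si](C(C)C)(C(C)C)C(C)C)c(C)c1O
F10 | step 9 | {3-butanoyl-4-[(tert-butyldimethylsilyl)oxy]-5-methyl-2,6-bis(triisopropylsilyloxy)phenyl}methyl acetate | CCCC(=O)c1c(O[Si](C(C)C)(C(C)C)C(C)C)c(COC(C)=O)c(O[Si](C(C)C)(C(C)C)C(C)C)c(C)c1O[Si](C)(C)C(C)(C)C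
F11 | step 9 | {3-(bromomethyl)-5-butanoyl-4-[(tert-butyldimethylsilyl)oxy]-2,6-bis(triisopropylsilyloxy)phenyl}methyl acetate | CCCC(=O)c1c(O[Si](C(C)C)(C(C)C)C(C)C)c(COC(C)=O)c(O[Si](C(C)C)(C(C)C)C(C)C)c(CBr)c1O[Si](C)(C)C(C)(C)C
F0 | step 11 | none | none
F0 | step 13 | none | none
A1 | alternative 1 | tri-O-benzyl ether of the target | CCCC(=O)c1c(OCc2ccccc2)c(CC2=C(O)C(C)(C)C(O)=C(C(C)=O)C2=O)c(OCc2ccccc2)c(CC2=C(O)C(C)(C)C(O)=C(C(=O)CC)C2=O)c1OCc1ccccc1
A2 | alternative 1 | 1-{3-[(3-acetyl-2,4,6-trihydroxy-5-methylphenyl)methyl]-2,4,6-tris(benzyloxy)-5-[(2,4,6-trihydroxy-3-methyl-5-propanoylphenyl)methyl]phenyl}butan-1-one | CCCC(=O)c1c(OCc2ccccc2)c(Cc2c(O)c(C)c(O)c(C(C)=O)c2O)c(OCc2ccccc2)c(Cc2c(O)c(C)c(O)c(C(=O)CC)c2O)c1OCc1ccccc1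
A3 | alternative 2 | 3-ethoxy-4,4-dimethylcyclobut-2-en-1-one | CCOC1=CC(=O)C1(C)C
A4 | alternative 2 | triisopropyl({3-[2,4,6-tris(benzyloxy)phenyl]prop-1-yn-1-yl}oxy)silane | CC(C)[Si](OC#CCc1c(OCc2ccccc2)cc(OCc2ccccc2)cc1OCc1ccccc1)(C(C)C)C(C)C
A5 | alternative 2 | 2-[2,4,6-tris(benzyloxy)benzyl]-5-ethoxy-6,6-dimethyl-3-(triisopropylsilyloxy)cyclohexa-2,4-dien-1-one | CCOC1=CC(O[Si](C(C)C)(C(C)C)C(C)C)=C(Cc2c(OCc3ccccc3)cc(OCc3ccccc3)cc2OCc2ccccc2)C(=O)C1(C)C
A6 | alternative 3 | methyl 5-{2,4,6-tris(benzyloxy)-3-butanoyl-5-[2-(3-ethyl-1,2-oxazol-5-yl)-5-methoxy-4,4-dimethyl-3,5-dioxopentyl]phenyl}-2,2-dimethyl-4-(3-methyl-1,2-oxazol-5-yl)-3-oxopentanoate (mixture of diastereomers) | CCCC(=O)c1c(OCc2ccccc2)c(CC(c2cc(C)no2)C(=O)C(C)(C)C(=O)OC)c(OCc2ccccc2)c(CC(c2cc(CC)no2)C(=O)C(C)(C)C(=O)OC)c1OCc1ccccc1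
A7 | alternative 3 | tri-O-benzyl ether of the target with both acyl carbonyls as exocyclic 1-aminoalkylidene groups (bis-enaminone) | CCCC(=O)c1c(OCc2ccccc2)c(CC2=C(O)C(C)(C)C(=O)C(=C(C)N)C2=O)c(OCc2ccccc2)c(CC2=C(O)C(C)(C)C(=O)C(=C(N)CC)C2=O)c1OCc1ccccc1
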